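The plan cuts the dihydrofuran ring at C2–C3, the bond joining the two adjacent oxygen-bearing carbons. It exploits the substitution of C1′, the alkene carbon on C2: its methylene and its acetoxymethyl group are what is left of two identical acetoxymethyl arms on an aryl enol ether. An allyliridium made from either arm adds through its oxygen-bearing terminus (C2) to the ortho aldehyde carbon (C3). This single operation closes ring O1–C2–C3–C3a–C7a, forms the C2–C3 bond, sets both stereocentres as the cis-(2R,3R) pair and releases the exocyclic alkene. The precursor is a 5-acetyl-4-silyloxysalicylaldehyde whose phenolic oxygen bears a CH=C(CH2OAc)2 group; angeloylation and desilylation complete the target.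

Key step: step 6

Assumption on numbering: benzofuran numbering is used (O1, C2, C3, C3a, C4 to C7, C7a); C1′ is the alkene carbon on C2.
Remark on the ligand: the SEGPHOS antipode that leads to (2R,3R) is the one used; the sense of induction of this new ring closure has to be settled in the first run.
Remark on the aryl part: in 5-acetyl-2,4-dihydroxybenzaldehyde both phenols are hydrogen-bonded to a carbonyl group and cannot be told apart reliably. The route therefore starts from 1, in which only the 2-hydroxyl is chelated; the free 4-hydroxyl is silylated first and the acetyl group is brought in at the brominated carbon, which also fixes its position.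
Remark on the enol ether: the alkenyl group is transferred from boron at room temperature, and the boron reagent is made by cross-metathesis, which has no E/Z issue because the two acetoxymethyl arms are identical.

Step 1
Reactants: 1 5-bromo-2,4-dihydroxybenzaldehyde
Product: 2 5-bromo-2-hydroxy-4-(triisopropylsilyloxy)benzaldehyde
Conditions: TIPSCl (1.05 equiv), imidazole (1.2 equiv), DMF, 0 °C to rt
Reagents that add atoms: triisopropylsilyl chloride, CC(C)[Si](Cl)(C(C)C)C(C)C
Why: Chemoselective O-silylation: the 2-hydroxyl is locked in a hydrogen bond to the aldehyde, so one equivalent of the bulky chlorosilane should silylate only the free and more acidic 4-hydroxyl.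

Step 2
Reactants: 2 5-bromo-2-hydroxy-4-(triisopropylsilyloxy)benzaldehyde, 3 tributyl(1-ethoxyvinyl)stannane
Product: 5 5-acetyl-2-hydroxy-4-(triisopropylsilyloxy)benzaldehyde, via 1-ethoxyvinyl arene 4 (not isolated)
Conditions: Pd(PPh3)4 (5 mol%), toluene, 100 °C; then 1 M HCl, THF, rt
Reagents that add atoms: water, O
Why: Stille coupling of the aryl bromide with the α-ethoxyvinyl stannane, followed by mild acid hydrolysis of the enol ether, is a standard acetyl-anion equivalent that places the acetyl group unambiguously at the former C–Br carbon and tolerates the free phenol, the aldehyde and the aryl silyl ether.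

Step 3
Reactants: 6 2-methylenepropane-1,3-diyl diacetate, 7 4,4,5,5-tetramethyl-2-vinyl-1,3,2-dioxaborolane (vinylboronic acid pinacol ester)
Product: 8 2-[(4,4,5,5-tetramethyl-1,3,2-dioxaborolan-2-yl)methylidene]propane-1,3-diyl diacetate
Conditions: second-generation Grubbs catalyst (5 mol%), 7 (2 equiv), CH2Cl2, 40 °C, argon sweep
Reagents that add atoms: none
Why: Olefin cross-metathesis of a 1,1-disubstituted alkene with a vinyl boronate is a known route to trisubstituted alkenyl boronates; 6 does not homodimerise readily and, since its two substituents are identical, the product has no E/Z isomers.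

Step 4
Reactants: 8 2-[(4,4,5,5-tetramethyl-1,3,2-dioxaborolan-2-yl)methylidene]propane-1,3-diyl diacetate
Product: 9 [3-acetoxy-2-(acetoxymethyl)prop-1-en-1-yl]boronic acid
Conditions: NaIO4 (3 equiv), NH4OAc (3 equiv), acetone/H2O (1:1), rt
Reagents that add atoms: water, O
Why: Oxidative cleavage of the pinacol unit by periodate drives the hydrolysis of the boronic ester under neutral aqueous conditions that leave the allylic acetates and the C=C bond untouched, and the free boronic acid transmetalates to copper far more readily than the pinacol ester.

Step 5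
Reactants: 5 5-acetyl-2-hydroxy-4-(triisopropylsilyloxy)benzaldehyde, 9 [3-acetoxy-2-(acetoxymethyl)prop-1-en-1-yl]boronic acid
Product: 10 5-acetyl-2-{[3-acetoxy-2-(acetoxymethyl)prop-1-en-1-yl]oxy}-4-(triisopropylsilyloxy)benzaldehyde
Conditions: Cu(OAc)2 (30 mol%), pyridine (3 equiv), 9 (2 equiv), 4 Å molecular sieves, CH2Cl2, O2 (1 atm), rt
Reagents that add atoms: none
Why: Chan–Lam oxidative coupling of a phenol with an alkenylboronic acid at copper forms aryl alkenyl ethers at room temperature with only pyridine as base and without fluoride, so the single free hydroxyl of 5 should be alkenylated while the allylic acetates, the aldehyde and the activated aryl silyl ether are spared.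

Step 6
Reactants: 10 5-acetyl-2-{[3-acetoxy-2-(acetoxymethyl)prop-1-en-1-yl]oxy}-4-(triisopropylsilyloxy)benzaldehyde
Product: 11 1-[(2R,3R)-2-(3-acetoxyprop-1-en-2-yl)-3-hydroxy-6-(triisopropylsilyloxy)-2,3-dihydrobenzofuran-5-yl]ethanone (2,3-cis)
Conditions: [Ir(cod)Cl]2 (2.5 mol%), SEGPHOS (5 mol%, enantiomer selected to give 11), 4-chloro-3-nitrobenzoic acid (10 mol%), Cs2CO3 (20 mol%), i-PrOH (2 equiv), THF (0.02 M), 80 °C
Reagents that add atoms: none
Why: Proposed new method: monovalent iridium carrying the bisphosphine and the cyclometalated nitrobenzoate ionises either of the two equivalent allylic acetates of 10 to a trivalent π-allyl, whose σ-form bound at the CH2 terminus is itself the nucleophile: it binds the ortho aldehyde and delivers the oxygen-bearing allyl carbon C2 to the carbonyl carbon C3 through a six-membered chair-like array, after which exchange of the iridium alkoxide with isopropanol and β-hydride elimination (acetone) return the catalyst to the monovalent state. The closest known reaction type is the intermolecular iridium-catalysed transfer-hydrogenative allylation of aldehydes by allylic acetates, including oxygen-substituted allyl donors that bond at the oxygen-bearing carbon; closing a ring in this way from an aryl enol ether has not been shown. Ring O1–C2–C3–C3a–C7a closes in a 5-exo-trig mode onto the aldehyde C=O. C2 and C3 are set together: the 2,3-cis relationship arises because C1′ and the carbonyl oxygen belong to the six-membered array while O1 and C3a belong to the nearly flat benzofuran ring that is forming, which allows only a cis-fused arrangement, and the (2R,3R) sense comes from the ligand enantiomer on iridium, which chooses the aldehyde face. No site selection between the acetates is needed because they are identical; bond formation at C2 instead of at the CH2 terminus is secured by the preference for the primary σ-allyl and by a five-membered ring being favoured over the seven-membered alternative; and chemoselectivity should hold because aryl ketones are not reduced under these conditions, the homoallylic product alcohol is shielded from dehydrogenation by olefin coordination, and high dilution disfavours allyl transfer between molecules from the remaining acetate.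

Step 7
Reactants: 11 1-[(2R,3R)-2-(3-acetoxyprop-1-en-2-yl)-3-hydroxy-6-(triisopropylsilyloxy)-2,3-dihydrobenzofuran-5-yl]ethanone, 12 angelic acid
Product: 14 (2R,3R)-5-acetyl-2-(3-acetoxyprop-1-en-2-yl)-6-(triisopropylsilyloxy)-2,3-dihydrobenzofuran-3-yl (Z)-2-methylbut-2-enoate, via angeloyl 2,4,6-trichlorobenzoyl anhydride 13 (not isolated)
Conditions: 12 (2 equiv), 2,4,6-trichlorobenzoyl chloride (2 equiv), Et3N (2.2 equiv), toluene, rt; then 11, toluene, 75 °C
Reagents that add atoms: 2,4,6-trichlorobenzoyl chloride, O=C(Cl)c1c(Cl)cc(Cl)cc1Cl (its atoms end in 13, none in 14)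
Why: Yamaguchi-type acylation through the mixed anhydride, run without a nucleophilic catalyst, transfers the angeloyl group from its unhindered carbonyl to the secondary benzylic alcohol and avoids the Z-to-E isomerisation to the tiglate that acylpyridinium intermediates cause; the C3–O bond is not broken, so the configuration is retained.

Step 8
Reactants: 14 (2R,3R)-5-acetyl-2-(3-acetoxyprop-1-en-2-yl)-6-(triisopropylsilyloxy)-2,3-dihydrobenzofuran-3-yl (Z)-2-methylbut-2-enoate
Product: 15 (2R,3R)-5-acetyl-2-(3-acetoxyprop-1-en-2-yl)-6-hydroxy-2,3-dihydrobenzofuran-3-yl (Z)-2-methylbut-2-enoate (target)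
Conditions: TBAF (1.1 equiv), AcOH (1.5 equiv), THF, 0 °C
Reagents that add atoms: none
Why: Fluoride-mediated cleavage of the aryl silyl ether is fast for a phenol activated by the ortho acetyl group, and the acetic acid buffer keeps the medium near neutral, so the acetate, the angelate and the sensitive benzylic C3–O bond should survive and neither stereocentre is touched.

Compound list
1 | 5-bromo-2,4-dihydroxybenzaldehyde | O=Cc1cc(Br)c(O)cc1O | starting material
2 | 5-bromo-2-hydroxy-4-(triisopropylsilyloxy)benzaldehyde | O=Cc1cc(Br)c(O[Si](C(C)C)(C(C)C)C(C)C)cc1O | intermediate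
3 | tributyl(1-ethoxyvinyl)stannane | CCCC[Sn](CCCC)(CCCC)C(=C)OCC | starting material
4 | 5-(1-ethoxyvinyl)-2-hydroxy-4-(triisopropylsilyloxy)benzaldehyde (not isolated) | C=C(OCC)c1cc(C=O)c(O)cc1O[Si](C(C)C)(C(C)C)C(C)C | intermediate
5 | 5-acetyl-2-hydroxy-4-(triisopropylsilyloxy)benzaldehyde | CC(=O)c1cc(C=O)c(O)cc1O[Si](C(C)C)(C(C)C)C(C)C | intermediate
6 | 2-methylenepropane-1,3-diyl diacetate | C=C(COC(C)=O)COC(C)=O | starting material
7 | 4,4,5,5-tetramethyl-2-vinyl-1,3,2-dioxaborolane | C=CB1OC(C)(C)C(C)(C)O1 | starting material
8 | 2-[(4,4,5,5-tetramethyl-1,3,2-dioxaborolan-2-yl)methylidene]propane-1,3-diyl diacetate | CC(=O)OCC(=CB1OC(C)(C)C(C)(C)O1)COC(C)=O | intermediate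
9 | [3-acetoxy-2-(acetoxymethyl)prop-1-en-1-yl]boronic acid | CC(=O)OCC(=CB(O)O)COC(C)=O | intermediate
10 | 5-acetyl-2-{[3-acetoxy-2-(acetoxymethyl)prop-1-en-1-yl]oxy}-4-(triisopropylsilyloxy)benzaldehyde (key-step precursor) | CC(=O)c1cc(C=O)c(OC=C(COC(C)=O)COC(C)=O)cc1O[Si](C(C)C)(C(C)C)C(C)C | intermediate
11 | 1-[(2R,3R)-2-(3-acetoxyprop-1-en-2-yl)-3-hydroxy-6-(triisopropylsilyloxy)-2,3-dihydrobenzofuran-5-yl]ethanone, 2,3-cis (key-step product) | C=C(COC(C)=O)[C@H]1Oc2cc(O[Si](C(C)C)(C(C)C)C(C)C)c(C(C)=O)cc2[C@H]1O | intermediate
12 | angelic acid, (Z)-2-methylbut-2-enoic acid | C/C=C(/C)C(=O)O | starting material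
13 | (Z)-2-methylbut-2-enoic 2,4,6-trichlorobenzoic anhydride (not isolated) | C/C=C(/C)C(=O)OC(=O)c1c(Cl)cc(Cl)cc1Cl | intermediate
14 | (2R,3R)-5-acetyl-2-(3-acetoxyprop-1-en-2-yl)-6-(triisopropylsilyloxy)-2,3-dihydrobenzofuran-3-yl (Z)-2-methylbut-2-enoate | C=C(COC(C)=O)[C@H]1Oc2cc(O[Si](C(C)C)(C(C)C)C(C)C)c(C(C)=O)cc2[C@H]1OC(=O)/C(C)=C\C | intermediate
15 | (2R,3R)-5-acetyl-2-(3-acetoxyprop-1-en-2-yl)-6-hydroxy-2,3-dihydrobenzofuran-3-yl (Z)-2-methylbut-2-enoate | C=C(COC(C)=O)[C@H]1Oc2cc(O)c(C(C)=O)cc2[C@H]1OC(=O)/C(C)=C\C | target

Total step count: 8. Longest linear sequence: 6 steps (steps 1, 2, 5, 6, 7, 8 from 1, or steps 3, 4, 5, 6, 7, 8 from 6).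

Steps most likely to fail

1. Step 6 (the proposed new method). The allylic acetate may fail to ionise at iridium, allyl transfer between molecules may outrun ring closure, the aldehyde may be reduced directly by transfer hydrogenation, or face selection at the aldehyde may be poor. The fallback sets out from 10 and comes back to the route at 11. It makes the same C2–C3 bond by the known palladium-catalysed, indium-mediated umpolung allylation of aldehydes by allylic acetates: Pd(PPh3)4 (5 mol%) and InI (1.2 equiv) in THF/DMI at rt. Zerovalent palladium ionises one acetate and monovalent indium iodide turns the π-allyl into an allylindium, which should add through its oxygen-bearing γ-carbon to the aldehyde in the same fused cyclic array and give the racemic 2,3-cis alcohol F1. The enantiomers are then separated by preparative chromatography on a chiral stationary phase (amylose tris(3,5-dimethylphenylcarbamate)); the (2R,3R) isomer is 11, at the cost of half the material.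

2. Step 5. The chelating, electron-poor salicylaldehyde may hold copper so firmly that transmetalation from boron becomes slow, and the boronic acid may be lost by protodeboronation or oxidative homocoupling. The fallback sets out from 9 and 5 and comes back at 10. It replaces the oxidative coupling by a halide-based one at monovalent copper: iododeboronation of 9 with N-iodosuccinimide in MeCN at rt should give 2-(iodomethylidene)propane-1,3-diyl diacetate F2, which is joined to phenol 5 in an Ullmann-type C–O coupling (CuI 10 mol%, N,N-dimethylglycine 20 mol%, Cs2CO3, toluene, 80 °C).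

3. Step 7. The angeloyl group may isomerise to the tigloyl (E) form during acyl transfer, the hindered cis alcohol may acylate slowly, or on heating the C3 oxygen may be lost by elimination to the benzofuran. The fallback sets out from 11 and comes back at 14. It forms the ester bond first and builds the alkene afterwards. Alcohol 11 is esterified at rt with 2-[bis(2,2,2-trifluoroethoxy)phosphoryl]propanoic acid (EDC·HCl, DMAP, CH2Cl2) to give (2R,3R)-5-acetyl-2-(3-acetoxyprop-1-en-2-yl)-6-(triisopropylsilyloxy)-2,3-dihydrobenzofuran-3-yl 2-[bis(2,2,2-trifluoroethoxy)phosphoryl]propanoate F3. A Still–Gennari olefination (KHMDS, 18-crown-6, THF, −78 °C, then acetaldehyde) should then give the Z-trisubstituted enoate 14 under kinetic control. The phosphonate C–H is far more acidic than the aryl methyl ketone, so one equivalent of base should deprotonate it selectively.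

Further compounds
F1 | step 6 | racemic 2,3-cis 1-[2-(3-acetoxyprop-1-en-2-yl)-3-hydroxy-6-(triisopropylsilyloxy)-2,3-dihydrobenzofuran-5-yl]ethanone, (2R,3R) and (2S,3S) in equal amounts | C=C(COC(C)=O)[C@H]1Oc2cc(O[Si](C(C)C)(C(C)C)C(C)C)c(C(C)=O)cc2[C@H]1O.C=C(COC(C)=O)[C@@H]1Oc2cc(O[Si](C(C)C)(C(C)C)C(C)C)c(C(C)=O)cc2[C@@H]1O
F2 | step 5 | 2-(iodomethylidene)propane-1,3-diyl diacetate | CC(=O)OCC(=CI)COC(C)=O
F3 | step 7 | (2R,3R)-5-acetyl-2-(3-acetoxyprop-1-en-2-yl)-6-(triisopropylsilyloxy)-2,3-dihydrobenzofuran-3-yl 2-[bis(2,2,2-trifluoroethoxy)phosphoryl]propanoate (both epimers at the phosphonate carbon) | C=C(COC(C)=O)[C@H]1Oc2cc(O[Si](C(C)C)(C(C)C)C(C)C)c(C(C)=O)cc2[C@H]1OC(=O)C(C)P(=O)(OCC(F)(F)F)OCC(F)(F)F
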